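The target is cut at the C18–O ester bond into a labdane alcohol, made from abietic acid, and a hydroxy acid. In the acid, the bond between carbinol carbon C7 and ring CH2 C8 of the trimethylcyclohexanol ring is formed by ring-rearrangement metathesis: a 1-methylcycloheptene from (S)-pulegone, with a butenyl group on quaternary C11, opens at C7=C1 as the six-membered ring closes at C7=C8. The step exploits that C7, ring CH C6 and side-chain carbons C5–C1 can form a seven-membered ring; this temporary ring relays the C3 methyl stereocentre to C6 and is unzipped into the side chain. Bromohydrin formation, debromination and cleavage of the released vinyl group complete the acid.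

Key step: step 5

Remark (labels): acid part C1 = carboxyl carbon, C3 = methyl-bearing CH, C6 = ring CH, C7 = carbinol carbon, C8–C10 = ring CH2, C11 = CMe2; diterpene part in labdane/abietane numbering.
Remark (assumption): (S)-(−)-pulegone, but-3-enylmagnesium bromide and abietic acid (purified from the technical grade through an amine salt) are taken as commercial; abietic acid already has the C4, C5, C9 and C10 configuration of the target.

Step 1
Reactants: 1 (S)-(−)-pulegone; 2 but-3-enylmagnesium bromide
Product: 5 (2R,5S)-5-methyl-2-(2-methylhex-5-en-2-yl)cyclohexan-1-one (trans-ketone), via bromomagnesium enolate 3 (not isolated), via cis-ketone 4 (not isolated)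
Conditions: CuBr·SMe2 (10 mol%), THF, −40 → 0 °C; aq. NH4Cl; then KOH, EtOH, reflux; chromatography
Reagents that add atoms: none
Why: Copper-catalysed conjugate addition of the Grignard reagent to the enone creates quaternary C11, and base equilibration of the epimerisable C6 should favour the diequatorial trans (menthone-type) ketone, so the C3 methyl stereocentre of pulegone sets C6 as R (the minor cis epimer is separated and re-equilibrated).

Step 2
Reactants: 5 trans-ketone
Product: 7 (2R,5S)-5-methyl-2-(2-methylhex-5-en-2-yl)cycloheptan-1-one, via α-trimethylsilyl ketone 6 (not isolated)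
Conditions: Me3SiCHN2, BF3·OEt2, CH2Cl2, −78 → −40 °C; then 1 M HCl, THF
Reagents that add atoms: (trimethylsilyl)diazomethane, C[Si](C)(C)C=[N+]=[N-]
Why: Lewis-acid-promoted diazoalkane homologation (Tiffeneau–Demjanov-type ring expansion) in which the less substituted α-carbon C2 migrates, so the new CH2 (C1) is inserted between C7 and C2 while the hindered C6–H is not enolised at low temperature.

Step 3
Reactants: 7 cycloheptanone
Product: 9 (4S,7R)-4-methyl-7-(2-methylhex-5-en-2-yl)cyclohept-1-en-1-yl trifluoromethanesulfonate, via lithium enolate 8 (not isolated)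
Conditions: LiN(i-Pr)2 (LDA), THF, −78 °C; then PhNTf2, −78 → 0 °C
Reagents that add atoms: N-phenyl-bis(trifluoromethanesulfonimide), O=S(=O)(N(c1ccccc1)S(=O)(=O)C(F)(F)F)C(F)(F)F
Why: Kinetic deprotonation takes the unhindered C1 methylene rather than the neopentyl-type C6–H, and O-triflation of the enolate fixes the C7=C1 regiochemistry and removes the epimerisable position.

Step 4
Reactants: 9 enol triflate
Product: 10 (4S,7R)-1,4-dimethyl-7-(2-methylhex-5-en-2-yl)cyclohept-1-ene
Conditions: MeMgBr, Fe(acac)3 (5 mol%), THF/NMP, −30 → 0 °C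
Reagents that add atoms: methylmagnesium bromide, C[Mg]Br
Why: Iron-catalysed Kumada-type cross-coupling of an alkenyl triflate with a methyl Grignard reagent replaces OTf by CH3 without moving the ring alkene; the terminal alkene is inert.

Step 5
Reactants: 10 1-methylcycloheptene with butenyl side chain
Product: 11 (6R)-1,5,5-trimethyl-6-[(3S)-3-methylhex-5-en-1-yl]cyclohex-1-ene
Conditions: second-generation Grubbs catalyst RuCl2(=CHPh)(PCy3)(H2IMes) (5 mol%), ethylene (1 atm), toluene, 60 °C
Reagents that add atoms: ethylene, C=C (supplies the terminal CH2 of the new vinyl group; the butenyl CH2 leaves as ethylene)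
Why: Ring-rearrangement metathesis: the ruthenium alkylidene formed at the terminal alkene (C8) adds across the trisubstituted ring alkene C7=C1 in a [2+2] step with Ru on C1 and the substituted C7 in the β-position of the ruthenacyclobutane, and cycloreversion gives the C7=C8 bond and a C1 alkylidene that ethylene releases as the vinyl group. The closest known reaction type is the tandem ring-opening/ring-closing metathesis of cycloalkenes that carry an alkenyl side chain. The six-membered carbocycle C6–C7–C8–C9–C10–C11 is closed by the ring-closing metathesis event (alkylidene–alkene [2+2]/retro-[2+2] giving an endocyclic trisubstituted alkene) while the seven-membered ring is opened. No stereocentre is formed: C6 (R) and C3 (S) are carried over unchanged, and C7 is set in step 6. The step needs the equilibrium on the product side and the right metallacycle regiochemistry; release of cycloheptene strain in favour of a cyclohexene, the gem-dimethyl group on C11 and the preference of ruthenium for the less substituted carbon C1 should secure both, and ethylene suppresses oligomers.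

Step 6
Reactants: 11 cyclohexene
Product: 12 (1S,2R,6S)-6-bromo-1,3,3-trimethyl-2-[(3S)-3-methylhex-5-en-1-yl]cyclohexan-1-ol (OH trans to the side chain; Br trans to OH)
Conditions: NBS, THF/H2O, 0 °C
Reagents that add atoms: N-bromosuccinimide, O=C1CCC(=O)N1Br; water, O
Why: Bromohydrin formation is selective for the trisubstituted ring alkene over the vinyl group; by analogy with peracid attack on α-ionone-type rings, the bromonium ion should form anti to the pseudoaxial C11 methyl (the face of the pseudoaxial C6 chain), and trans-diaxial opening by water at tertiary C7 then places OH trans to the chain.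

Step 7
Reactants: 12 bromohydrin
Product: 13 (1R,2R)-1,3,3-trimethyl-2-[(3S)-3-methylhex-5-en-1-yl]cyclohexan-1-ol
Conditions: Bu3SnH, AIBN (cat.), toluene, 80 °C
Reagents that add atoms: none
Why: Radical chain dehalogenation removes the secondary bromide at C8 without touching C7, the tertiary alcohol or the vinyl group.

Step 8
Reactants: 13 tertiary alcohol with terminal alkene
Product: 14 (3S)-5-[(1R,2R)-2-hydroxy-2,6,6-trimethylcyclohexyl]-3-methylpentanoic acid
Conditions: RuCl3·xH2O (cat.), NaIO4, CCl4/MeCN/H2O, rt
Reagents that add atoms: sodium periodate, [Na+].[O-]I(=O)(=O)=O; water, O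
Why: Ruthenium tetroxide-catalysed oxidative cleavage converts the monosubstituted alkene into the acid one carbon shorter (C1), the tertiary alcohol being stable to the oxidant.

Step 9
Reactants: 15 abietic acid
Product: 16 abietinol (abieta-7,13-dien-18-ol)
Conditions: LiAlH4, THF, 0 °C → reflux
Reagents that add atoms: none
Why: Hydride reduction of the hindered C18 acid to the primary alcohol; the diene and all stereocentres are untouched.

Step 10
Reactants: 16 abietinol
Product: 18 18-hydroxy-13-oxo-13,14-secoabiet-7-en-14-al, via syn-13,14-diol 17 (not isolated)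
Conditions: OsO4 (2 mol%), NMO, acetone/H2O, rt; then NaIO4
Reagents that add atoms: N-methylmorpholine N-oxide, C[N+]1([O-])CCOCC1; water, O
Why: Catalytic OsO4/NMO dihydroxylation should be selective for the less hindered C13=C14 bond of the heteroannular diene, and periodate glycol cleavage then opens ring C to the isopropyl ketone and the C7=C8 enal without affecting C9.

Step 11
Reactants: 18 keto enal
Product: 20 18-hydroxy-13,14-secoabiet-8(14)-en-13-one (exocyclic methylene = labdane C17), via tosylhydrazone 19 (not isolated)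
Conditions: TsNHNH2, EtOH, rt; then catecholborane, CHCl3, 0 °C; then NaOAc·3H2O, reflux
Reagents that add atoms: 4-methylbenzenesulfonohydrazide, Cc1ccc(cc1)S(=O)(=O)NN (atoms in 19 only)
Why: The hydrazone forms only at the aldehyde, and its reduction gives an allyl diazene that loses N2 by retro-ene hydrogen transfer to C7, so the alkene moves to the exocyclic C8=C14 position (reductive alkene transposition of an α,β-unsaturated tosylhydrazone).

Step 12
Reactants: 20 isopropyl ketone
Product: 22 isopropyl 18-hydroxy-14,15,16-trinorlabd-8(17)-en-13-oate, via trimethylsilyl ether 21 (not isolated)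
Conditions: (Me3SiO)2, Me3SiOTf (cat.), CH2Cl2, −40 → 0 °C; then 1 M HCl, THF
Reagents that add atoms: bis(trimethylsilyl) peroxide, C[Si](C)(C)OO[Si](C)(C)C
Why: Baeyer–Villiger oxidation with the silyl peroxide inserts oxygen on the side of the better migrating secondary (isopropyl) carbon and, unlike a peracid, should leave the exocyclic alkene unepoxidised; the transiently silylated C18 hydroxyl is freed on work-up.

Step 13
Reactants: 22 isopropyl ester
Product: 24 18-hydroxy-14,15-dinorlabd-8(17)-en-13-one (methyl ketone), via Weinreb amide 23 (not isolated)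
Conditions: MeNH(OMe)·HCl, i-PrMgCl, THF, −20 °C; then MeMgBr, 0 °C; aq. NH4Cl
Reagents that add atoms: methylmagnesium bromide, C[Mg]Br; N,O-dimethylhydroxylamine hydrochloride, CNOC.Cl (atoms in 23 only)
Why: Aminolysis of the ester by the magnesium amide gives the Weinreb amide, whose chelated adduct with MeMgBr collapses only on work-up, so the methyl ketone forms without over-addition (extra Grignard reagent covers the free hydroxyl).

Step 14
Reactants: 24 methyl ketone
Product: 25 methyl (13E)-18-hydroxylabda-8(17),13-dien-15-oate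
Conditions: (MeO)2P(O)CH2CO2Me, NaH, THF, 0 °C → reflux; chromatography
Reagents that add atoms: trimethyl phosphonoacetate, COC(=O)CP(=O)(OC)OC
Why: Horner–Wadsworth–Emmons olefination of the methyl ketone should give mainly the E trisubstituted enoate (ester trans to the chain), the minor Z isomer being removed by chromatography.

Step 15
Reactants: 14 hydroxy acid; 25 labdane alcohol
Product: 27 target ester, via mixed anhydride 26 (not isolated)
Conditions: 2,4,6-Cl3C6H2COCl, Et3N, THF, rt; then 25, DMAP, toluene, rt → 50 °C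
Reagents that add atoms: 2,4,6-trichlorobenzoyl chloride, O=C(Cl)c1c(Cl)cc(Cl)cc1Cl (atoms in 26 only)
Why: Yamaguchi esterification through the mixed anhydride acylates the primary neopentyl C18 hydroxyl, while the hindered tertiary hydroxyl of the acid should not react.

Compound list
1 | (S)-(−)-pulegone | O=C1C[C@@H](C)CCC1=C(C)C | starting material
2 | but-3-enylmagnesium bromide | C=CCC[Mg]Br | starting material
3 | bromomagnesium enolate of 5 | Br[Mg]OC1=C(C(C)(C)CCC=C)CC[C@H](C)C1 | intermediate
4 | (2S,5S)-5-methyl-2-(2-methylhex-5-en-2-yl)cyclohexan-1-one (cis-ketone) | O=C1C[C@@H](C)CC[C@H]1C(C)(C)CCC=C | intermediate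
5 | (2R,5S)-5-methyl-2-(2-methylhex-5-en-2-yl)cyclohexan-1-one (trans-ketone) | O=C1C[C@@H](C)CC[C@@H]1C(C)(C)CCC=C | intermediate
6 | (2R,5S)-5-methyl-2-(2-methylhex-5-en-2-yl)-7-(trimethylsilyl)cycloheptan-1-one | O=C1C([Si](C)(C)C)C[C@@H](C)CC[C@@H]1C(C)(C)CCC=C | intermediate
7 | (2R,5S)-5-methyl-2-(2-methylhex-5-en-2-yl)cycloheptan-1-one | O=C1CC[C@@H](C)CC[C@@H]1C(C)(C)CCC=C | intermediate
8 | lithium (4S,7R)-4-methyl-7-(2-methylhex-5-en-2-yl)cyclohept-1-en-1-olate | [Li]OC1=CC[C@@H](C)CC[C@@H]1C(C)(C)CCC=C | intermediate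
9 | (4S,7R)-4-methyl-7-(2-methylhex-5-en-2-yl)cyclohept-1-en-1-yl trifluoromethanesulfonate | O=S(=O)(OC1=CC[C@@H](C)CC[C@@H]1C(C)(C)CCC=C)C(F)(F)F | intermediate
10 | (4S,7R)-1,4-dimethyl-7-(2-methylhex-5-en-2-yl)cyclohept-1-ene | CC1=CC[C@@H](C)CC[C@@H]1C(C)(C)CCC=C | intermediate
11 | (6R)-1,5,5-trimethyl-6-[(3S)-3-methylhex-5-en-1-yl]cyclohex-1-ene | C=CC[C@@H](C)CC[C@@H]1C(C)(C)CCC=C1C | intermediate
12 | (1S,2R,6S)-6-bromo-1,3,3-trimethyl-2-[(3S)-3-methylhex-5-en-1-yl]cyclohexan-1-ol | C=CC[C@@H](C)CC[C@@H]1C(C)(C)CC[C@H](Br)[C@@]1(C)O | intermediate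
13 | (1R,2R)-1,3,3-trimethyl-2-[(3S)-3-methylhex-5-en-1-yl]cyclohexan-1-ol | C=CC[C@@H](C)CC[C@@H]1C(C)(C)CCC[C@@]1(C)O | intermediate
14 | (3S)-5-[(1R,2R)-2-hydroxy-2,6,6-trimethylcyclohexyl]-3-methylpentanoic acid | OC(=O)C[C@@H](C)CC[C@@H]1C(C)(C)CCC[C@@]1(C)O | intermediate
15 | abietic acid (abieta-7,13-dien-18-oic acid) | CC(C)C1=CC2=CC[C@H]3[C@](C)(C(=O)O)CCC[C@]3(C)[C@H]2CC1 | starting material
16 | abietinol (abieta-7,13-dien-18-ol) | CC(C)C1=CC2=CC[C@H]3[C@](C)(CO)CCC[C@]3(C)[C@H]2CC1 | intermediate
17 | abiet-7-ene-13,14,18-triol (syn-13,14-diol, face immaterial) | CC(C)C1(O)C(O)C2=CC[C@H]3[C@](C)(CO)CCC[C@]3(C)[C@H]2CC1 | intermediate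
18 | 18-hydroxy-13-oxo-13,14-secoabiet-7-en-14-al | O=CC1=CC[C@H]2[C@](C)(CO)CCC[C@]2(C)[C@H]1CCC(=O)C(C)C | intermediate
19 | 14-(4-methylbenzenesulfonyl)hydrazone of 18 | Cc1ccc(cc1)S(=O)(=O)NN=CC1=CC[C@H]2[C@](C)(CO)CCC[C@]2(C)[C@H]1CCC(=O)C(C)C | intermediate
20 | 18-hydroxy-13,14-secoabiet-8(14)-en-13-one | C=C1CC[C@H]2[C@](C)(CO)CCC[C@]2(C)[C@H]1CCC(=O)C(C)C | intermediate
21 | isopropyl 18-(trimethylsilyloxy)-14,15,16-trinorlabd-8(17)-en-13-oate | C=C1CC[C@H]2[C@](C)(CO[Si](C)(C)C)CCC[C@]2(C)[C@H]1CCC(=O)OC(C)C | intermediate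
22 | isopropyl 18-hydroxy-14,15,16-trinorlabd-8(17)-en-13-oate | C=C1CC[C@H]2[C@](C)(CO)CCC[C@]2(C)[C@H]1CCC(=O)OC(C)C | intermediate
23 | 18-hydroxy-N-methoxy-N-methyl-14,15,16-trinorlabd-8(17)-en-13-amide | C=C1CC[C@H]2[C@](C)(CO)CCC[C@]2(C)[C@H]1CCC(=O)N(C)OC | intermediate
24 | 18-hydroxy-14,15-dinorlabd-8(17)-en-13-one | C=C1CC[C@H]2[C@](C)(CO)CCC[C@]2(C)[C@H]1CCC(C)=O | intermediate
25 | methyl (13E)-18-hydroxylabda-8(17),13-dien-15-oate | C=C1CC[C@H]2[C@](C)(CO)CCC[C@]2(C)[C@H]1CC/C(C)=C/C(=O)OC | intermediate
26 | mixed anhydride of 14 with 2,4,6-trichlorobenzoic acid | O=C(OC(=O)C[C@@H](C)CC[C@@H]1C(C)(C)CCC[C@@]1(C)O)c1c(Cl)cc(Cl)cc1Cl | intermediate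
27 | methyl (13E)-18-{[(3S)-5-((1R,2R)-2-hydroxy-2,6,6-trimethylcyclohexyl)-3-methylpentanoyl]oxy}labda-8(17),13-dien-15-oate (CNP0174687.1) | C=C1CC[C@H]2[C@](C)(COC(=O)C[C@@H](C)CC[C@@H]3C(C)(C)CCC[C@@]3(C)O)CCC[C@]2(C)[C@H]1CC/C(C)=C/C(=O)OC | target

Total step count: 15. Longest linear sequence: 9 steps (steps 1–8 and 15, from (S)-pulegone).

Steps most likely to fail

1. Step 5 (key step): the catalyst may stall on the trisubstituted ring alkene, or cross-metathesis oligomers may form instead of ring rearrangement. The fallback opens the ring oxidatively and then uses an ordinary ring-closing metathesis. It sets out from 10: mCPBA (CH2Cl2, 0 °C) should epoxidise the trisubstituted ring alkene selectively to the cycloheptene oxide F1. H5IO6 (THF/H2O) then cleaves this to the keto aldehyde F2. Salt-free Ph3P=CH2 (THF, −78 → 0 °C, both carbonyls) gives the triene F3. Ring-closing metathesis of its isopropenyl and butenyl groups with the same ruthenium catalyst closes the six-membered ring and comes back to the route at 11.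

2. Step 6: facial selectivity of bromonium formation and opening may be poor or reversed, which would give the C7 epimer.

3. Step 12: oxygen insertion at the hindered acyclic ketone may be sluggish, or the Lewis acid may shift the exocyclic alkene into the ring. The fallback replaces the Baeyer–Villiger step by enolate oxygenation and glycol-type cleavage. It sets out from 20: KOtBu, O2, P(OEt)3 (t-BuOH/DME, −20 °C) should hydroxylate the tertiary α-carbon to the α-hydroxy ketone F4. Pb(OAc)4 in MeOH/benzene cleaves it to the methyl ester F5. F5 under the conditions of step 13 comes back to the route at 24.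

Further compounds
F1 | step 5 | 1,2-epoxide of 10 (8-oxabicyclo[5.1.0]octane; epoxide face immaterial) | CC12OC1C[C@@H](C)CC[C@@H]2C(C)(C)CCC=C
F2 | step 5 | (3S,6R)-6-acetyl-3,7,7-trimethylundec-10-enal | CC(=O)[C@H](CC[C@H](C)CC=O)C(C)(C)CCC=C
F3 | step 5 | (4S,7S)-4,8,8-trimethyl-7-(prop-1-en-2-yl)dodeca-1,11-diene | CC(=C)[C@H](CC[C@H](C)CC=C)C(C)(C)CCC=C
F4 | step 12 | 15,18-dihydroxy-13,14-secoabiet-8(14)-en-13-one | C=C1CC[C@H]2[C@](C)(CO)CCC[C@]2(C)[C@H]1CCC(=O)C(C)(C)O
F5 | step 12 | methyl 18-hydroxy-14,15,16-trinorlabd-8(17)-en-13-oate | C=C1CC[C@H]2[C@](C)(CO)CCC[C@]2(C)[C@H]1CCC(=O)OC
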